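The dimethylpyran ring (ring D of the chroman unit: O1, C2, C3, C4, C4a, C8a) is cut into a 2-fluoro-3-alkoxybenzaldehyde and 2-hydroxy-2-methylpropanal. The key step exploits two features: C8a lies ortho to the formyl carbon C4, so its fluoride is displaced by the tertiary alkoxide O1, and C3/C4 are adjacent carbinol carbons next to quaternary C2, so a chiral triazolylidene can join the two formyl carbons by a crossed benzoin closure. One flask thus gives the (3S) ketol of ring D. Hydroxyl-directed reduction sets C4, and C–H borylation followed by rhodium-catalysed asymmetric addition to a chromone builds the (2S)-flavanone (rings A and C).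

Key step: step 3

Assumption: the sense of induction of the triazolium salt [(5aS,10bR) antipode taken to give 3S] and of the bisphosphine [(S) antipode taken to give 2S] is inferred by analogy with related substrates; the mirror-image catalyst is used if the sense proves opposite.

Step 1
Reactants: 1 2-fluoro-3-hydroxybenzaldehyde
Product: 2 2-fluoro-3-[(4-methoxybenzyl)oxy]benzaldehyde
Conditions: 4-methoxybenzyl chloride, K2CO3, DMF, rt
Reagents that add atoms: 4-methoxybenzyl chloride, COc1ccc(CCl)cc1
Why: Williamson etherification of the phenoxide, the only acidic site; the 4-methoxybenzyl group is chosen because each of its ring C–H bonds has an ortho substituent, so it should stay untouched in the later C–H borylation, and it is removed by hydrogenolysis.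

Step 2
Reactants: 3 2-methylbut-3-en-2-ol
Product: 5 2-hydroxy-2-methylpropanal, via ozonide 4 (not isolated)
Conditions: O3, CH2Cl2, −78 °C; then Me2S, −78 °C to rt; used freshly
Reagents that add atoms: ozone, [O-][O+]=O
Why: Ozonolysis with reductive work-up (Criegee mechanism) cleaves the terminal alkene to the alpha-quaternary hydroxy aldehyde, which cannot enolise; no stereocentre is present.

Step 3
Reactants: 2 2-fluoro-3-[(4-methoxybenzyl)oxy]benzaldehyde; 5 2-hydroxy-2-methylpropanal
Product: 7 (3S)-3-hydroxy-8-[(4-methoxybenzyl)oxy]-2,2-dimethylchroman-4-one, via ether dialdehyde 6 (not isolated)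
Conditions: NaH (1.1 equiv), THF/DMF 4:1, 0 °C to rt; then (5aS,10bR)-N-pentafluorophenyl aminoindanol-derived triazolium tetrafluoroborate (10 mol%), toluene, rt; AcOH quench
Reagents that add atoms: none
Why: The sodium alkoxide of 5 displaces the fluoride of 2 by addition–elimination (SNAr) at C8a, which the ortho formyl group activates, and gives dialdehyde 6; the triazolylidene set free by the leftover alkoxide then adds to the aryl formyl carbon C4, and the resulting acyl-anion equivalent (Breslow intermediate) attacks the formyl carbon C3 before the carbene leaves. The closest known reaction types are the alkoxide SNAr of 2-fluorobenzaldehydes and the triazolium-catalysed intramolecular crossed benzoin reaction that leads to 3-hydroxychroman-4-ones. Ring D closes in the C3–C4 bond formation as a 6-exo-trig attack on the C3 carbonyl, the O1–C8a bond having been formed between the two components just before in the same flask. The only new stereocentre, C3 (S in the ketol, the same spatial arrangement as R in the diol), is set by the catalyst, whose fused indane ring shields one face of the acyl-anion equivalent. The step needs chemoselectivity between the two formyl groups and freedom from enolisation: the C3 aldehyde is alpha-quaternary, so it is slow to form its own acyl-anion equivalent and cannot enolise or undergo aldol reactions, and only the fluorine ortho to the formyl group is activated for displacement.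

Step 4
Reactants: 7 (3S)-3-hydroxy-8-[(4-methoxybenzyl)oxy]-2,2-dimethylchroman-4-one
Product: 8 (3R,4S)-8-[(4-methoxybenzyl)oxy]-2,2-dimethylchroman-3,4-diol
Conditions: Me4NBH(OAc)3, MeCN/AcOH 1:1, −30 to 0 °C
Reagents that add atoms: none
Why: Hydroxyl-directed reduction (Evans–Saksena type): the C3 hydroxyl exchanges an acetate on boron and the hydride is delivered intramolecularly to the face of the C4 carbonyl that carries O3, so the new C4 hydroxyl should end up trans and C4 becomes S.

Step 5
Reactants: 8 (3R,4S)-8-[(4-methoxybenzyl)oxy]-2,2-dimethylchroman-3,4-diol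
Product: 10 (3R,4S)-8-[(4-methoxybenzyl)oxy]-2,2-dimethyl-6-(4,4,5,5-tetramethyl-1,3,2-dioxaborolan-2-yl)chroman-3,4-diol, via trisboryl intermediate 9 (not isolated)
Conditions: HBpin (3.5 equiv), [Ir(OMe)(cod)]2 (2 mol%), 4,4'-di-tert-butyl-2,2'-bipyridine (4 mol%), THF, 60 °C; then MeOH, rt
Reagents that add atoms: pinacolborane, [H]B1OC(C)(C)C(C)(C)O1
Why: Iridium-catalysed C–H borylation under steric control: both hydroxyls are first borylated by HBpin with loss of H2, then only C6–H, the one ring C–H without an ortho substituent, is borylated, and methanol cleaves the two borate esters while the aryl boronate stays.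

Step 6
Reactants: 11 7-hydroxy-4H-chromen-4-one
Product: 12 7-(benzyloxy)-4H-chromen-4-one
Conditions: BnBr, K2CO3, acetone, reflux
Reagents that add atoms: benzyl bromide, BrCc1ccccc1
Why: Williamson etherification of the acidic 7-hydroxyl, which must be capped because a chromone phenoxide would deactivate the enone toward conjugate addition.

Step 7
Reactants: 10 (3R,4S)-8-[(4-methoxybenzyl)oxy]-2,2-dimethyl-6-(4,4,5,5-tetramethyl-1,3,2-dioxaborolan-2-yl)chroman-3,4-diol; 12 7-(benzyloxy)-4H-chromen-4-one
Product: 13 (2S)-7-(benzyloxy)-2-{(3R,4S)-3,4-dihydroxy-8-[(4-methoxybenzyl)oxy]-2,2-dimethylchroman-6-yl}chroman-4-one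
Conditions: [Rh(OH)(cod)]2 (2.5 mol%), (S)-2,2'-bis[bis(3,4,5-trifluorophenyl)phosphino]-6,6'-dimethoxy-1,1'-biphenyl (5.5 mol%), dioxane/H2O 10:1, 50 °C
Reagents that add atoms: none
Why: Hayashi–Miyaura rhodium-catalysed asymmetric 1,4-addition: the aryl group passes from boron to the rhodium hydroxide, inserts into C2=C3 of the chromone and the oxa-allyl rhodium is hydrolysed, the ligand alone (catalyst control, the diol being remote) setting flavanone C2 as S, while the base-free medium should avoid ring opening of the flavanone.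

Step 8
Reactants: 13 (2S)-7-(benzyloxy)-2-{(3R,4S)-3,4-dihydroxy-8-[(4-methoxybenzyl)oxy]-2,2-dimethylchroman-6-yl}chroman-4-one
Product: 14 (2S)-7-hydroxy-2-[(3R,4S)-3,4,8-trihydroxy-2,2-dimethylchroman-6-yl]chroman-4-one (CNP0281318.3)
Conditions: H2 (1 atm), Pd/C, EtOAc/MeOH, rt
Reagents that add atoms: none
Why: Hydrogenolysis of the two benzyl-type aryl ethers under neutral conditions at room temperature, which should leave the enolisable flavanone C2 and the benzylic C4 carbinol untouched; no stereocentre is formed.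

Compound list
1 | 2-fluoro-3-hydroxybenzaldehyde | O=Cc1cccc(O)c1F | starting material
2 | 2-fluoro-3-[(4-methoxybenzyl)oxy]benzaldehyde | O=Cc1cccc(OCc2ccc(OC)cc2)c1F | intermediate
3 | 2-methylbut-3-en-2-ol | CC(C)(O)C=C | starting material
4 | 3-(2-hydroxypropan-2-yl)-1,2,4-trioxolane (ozonide, not isolated) | CC(C)(O)C1OCOO1 | intermediate
5 | 2-hydroxy-2-methylpropanal | CC(C)(O)C=O | intermediate
6 | 3-[(4-methoxybenzyl)oxy]-2-[(2-methyl-1-oxopropan-2-yl)oxy]benzaldehyde (not isolated) | O=Cc1cccc(OCc2ccc(OC)cc2)c1OC(C)(C)C=O | intermediate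
7 | (3S)-3-hydroxy-8-[(4-methoxybenzyl)oxy]-2,2-dimethylchroman-4-one | CC1(C)Oc2c(OCc3ccc(OC)cc3)cccc2C(=O)[C@H]1O | intermediate
8 | (3R,4S)-8-[(4-methoxybenzyl)oxy]-2,2-dimethylchroman-3,4-diol | CC1(C)Oc2c(OCc3ccc(OC)cc3)cccc2[C@H](O)[C@H]1O | intermediate
9 | (3R,4S)-8-[(4-methoxybenzyl)oxy]-2,2-dimethyl-6-(4,4,5,5-tetramethyl-1,3,2-dioxaborolan-2-yl)-3,4-bis[(4,4,5,5-tetramethyl-1,3,2-dioxaborolan-2-yl)oxy]chroman (not isolated) | CC1(C)Oc2c(OCc3ccc(OC)cc3)cc(B3OC(C)(C)C(C)(C)O3)cc2[C@H](OB2OC(C)(C)C(C)(C)O2)[C@H]1OB1OC(C)(C)C(C)(C)O1 | intermediate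
10 | (3R,4S)-8-[(4-methoxybenzyl)oxy]-2,2-dimethyl-6-(4,4,5,5-tetramethyl-1,3,2-dioxaborolan-2-yl)chroman-3,4-diol | CC1(C)Oc2c(OCc3ccc(OC)cc3)cc(B3OC(C)(C)C(C)(C)O3)cc2[C@H](O)[C@H]1O | intermediate
11 | 7-hydroxy-4H-chromen-4-one | O=c1ccoc2cc(O)ccc12 | starting material
12 | 7-(benzyloxy)-4H-chromen-4-one | O=c1ccoc2cc(OCc3ccccc3)ccc12 | intermediate
13 | (2S)-7-(benzyloxy)-2-{(3R,4S)-3,4-dihydroxy-8-[(4-methoxybenzyl)oxy]-2,2-dimethylchroman-6-yl}chroman-4-one | CC1(C)Oc2c(OCc3ccc(OC)cc3)cc([C@@H]3CC(=O)c4ccc(OCc5ccccc5)cc4O3)cc2[C@H](O)[C@H]1O | intermediate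
14 | (2S)-7-hydroxy-2-[(3R,4S)-3,4,8-trihydroxy-2,2-dimethylchroman-6-yl]chroman-4-one | CC1(C)Oc2c(O)cc([C@@H]3CC(=O)c4ccc(O)cc4O3)cc2[C@H](O)[C@H]1O | target

Total step count: 8. Longest linear sequence: 6 (steps 1, 3, 4, 5, 7, 8).

Steps most likely to fail

Step 3. What may go wrong:
- base-induced alpha-ketol rearrangement or oligomerisation of the alkoxide of 5 before the etherification;
- slow displacement at a fluoride flanked by two ortho groups;
- carbene attack at the alpha-aryloxy aldehyde with loss of aryloxide;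
- erosion of the C3 configuration by enolisation of the ketol.

Fallback (olefin metathesis and asymmetric epoxidation in place of the benzoin closure; sets out from 2, returns at 8, so it also bypasses step 4): 2 is etherified with the sodium alkoxide of 3 (NaH, DMF, 0 °C to rt) to 3-[(4-methoxybenzyl)oxy]-2-[(2-methylbut-3-en-2-yl)oxy]benzaldehyde F1. Wittig methylenation (Ph3P=CH2, THF) gives 1-ethenyl-3-[(4-methoxybenzyl)oxy]-2-[(2-methylbut-3-en-2-yl)oxy]benzene F2. Ring-closing metathesis with the second-generation Grubbs catalyst RuCl2(=CHPh)(PCy3)(H2IMes) in CH2Cl2 should give 8-[(4-methoxybenzyl)oxy]-2,2-dimethyl-2H-chromene F3. Jacobsen epoxidation [(R,R)-(salen)MnCl, NaOCl, 4-phenylpyridine N-oxide, CH2Cl2, 0 °C] should give (3R,4R)-3,4-epoxy-8-[(4-methoxybenzyl)oxy]-2,2-dimethylchroman F4. Dilute aqueous H2SO4 in acetone then opens the epoxide at the benzylic C4 with inversion to the trans-diol 8.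

Step 7. What may go wrong:
- slow transfer of the aryl group from the pinacol boronate to rhodium, with protodeboronation taking over;
- 1,2-addition of the aryl rhodium species to the product ketone;
- loss of the C2 configuration through reversible ring opening of the flavanone.

Fallback (a cationic divalent palladium/pyridine–oxazoline manifold acting on the free boronic acid instead of the rhodium hydroxide/boronate ester manifold; sets out from 10, returns at 13): boron exchange of 10 with methylboronic acid (acetone/water, trace of acid) gives [(3R,4S)-3,4-dihydroxy-8-[(4-methoxybenzyl)oxy]-2,2-dimethylchroman-6-yl]boronic acid F5. F5 is then added to 12 under Pd(OCOCF3)2, (R)-4-tert-butyl-2-(pyridin-2-yl)-4,5-dihydro-1,3-oxazole, NH4PF6, water, 1,2-dichloroethane, 60 °C; the ligand antipode is again assigned by analogy. This should give 13.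

Step 4. What may go wrong:
- poor facial selectivity, because external hydride attack anti to the axial C2 methyl group leads to the cis-diol;
- acid-promoted ionisation at the benzylic C4.

Fallback (undirected reduction followed by inversion at C4; sets out from 7, returns at 8): 7 is reduced with NaBH4 (MeOH, 0 °C) to (3R,4R)-8-[(4-methoxybenzyl)oxy]-2,2-dimethylchroman-3,4-diol F6. Mitsunobu reaction at the benzylic C4 hydroxyl (PPh3, diisopropyl azodicarboxylate, 4-nitrobenzoic acid, THF) with inversion gives (3R,4S)-3-hydroxy-8-[(4-methoxybenzyl)oxy]-2,2-dimethylchroman-4-yl 4-nitrobenzoate F7. K2CO3 in MeOH removes the ester to give 8.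

Further compounds
F1 | step 3 | 3-[(4-methoxybenzyl)oxy]-2-[(2-methylbut-3-en-2-yl)oxy]benzaldehyde | O=Cc1cccc(OCc2ccc(OC)cc2)c1OC(C)(C)C=C
F2 | step 3 | 1-ethenyl-3-[(4-methoxybenzyl)oxy]-2-[(2-methylbut-3-en-2-yl)oxy]benzene | C=Cc1cccc(OCc2ccc(OC)cc2)c1OC(C)(C)C=C
F3 | step 3 | 8-[(4-methoxybenzyl)oxy]-2,2-dimethyl-2H-chromene | CC1(C)Oc2c(OCc3ccc(OC)cc3)cccc2C=C1
F4 | step 3 | (3R,4R)-3,4-epoxy-8-[(4-methoxybenzyl)oxy]-2,2-dimethylchroman | CC1(C)Oc2c(OCc3ccc(OC)cc3)cccc2[C@H]3O[C@@H]13
F5 | step 7 | [(3R,4S)-3,4-dihydroxy-8-[(4-methoxybenzyl)oxy]-2,2-dimethylchroman-6-yl]boronic acid | CC1(C)Oc2c(OCc3ccc(OC)cc3)cc(B(O)O)cc2[C@H](O)[C@H]1O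
F6 | step 4 | (3R,4R)-8-[(4-methoxybenzyl)oxy]-2,2-dimethylchroman-3,4-diol | CC1(C)Oc2c(OCc3ccc(OC)cc3)cccc2[C@@H](O)[C@H]1O
F7 | step 4 | (3R,4S)-3-hydroxy-8-[(4-methoxybenzyl)oxy]-2,2-dimethylchroman-4-yl 4-nitrobenzoate | CC1(C)Oc2c(OCc3ccc(OC)cc3)cccc2[C@H](OC(=O)c2ccc(cc2)[N+](=O)[O-])[C@H]1O
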